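Ring B is closed last at C7–C8 (target numbering: ring A = C1–C4, C4a, C8a; ring B = C4a–C8a). Ring-closing metathesis joins the C8a vinyl group to a 1,1-disubstituted alkene on C7. The C7=C8 olefin so formed then slides to C6=C7, driven by the doubly activated C6–H of the ring-B β-keto ester, which leaves C7–C8 as the ring-closing single bond. The precursor is a monocyclic ring-A triester. Its four stereocentres come from an endo Diels–Alder reaction of a 2-pyrone, used as a cyclic Z-dienoate, with (5S)-5-menthyloxybutenolide, followed by SmI2 scission of the lactone bridge.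

Key step: step 9

Assumption: (5S)-5-[(1S,2R,5S)-menthyloxy]furan-2(5H)-one (7), the antipode of the more common (5R)-l-menthyl reagent, is taken as a commercial starting material.
Remark: target numbering (C1, C2, C3, C4, C4a, C5–C8, C8a) is used for the corresponding atoms of all intermediates.

Step 1
Reactants: 1 octadecan-2-one; 2 trimethyl phosphonoacetate
Product: 3 methyl (2E)-3-methylnonadec-2-enoate
Conditions: NaH, THF, 0 °C → 65 °C; E isomer separated on silica
Reagents that add atoms: none
Why: Horner–Wadsworth–Emmons olefination of a methyl ketone should give mainly the E enoate (ester trans to the long chain, cis to the methyl group), and the minor Z isomer is removed.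

Step 2
Reactants: 3 methyl (2E)-3-methylnonadec-2-enoate; 4 dimethyl oxalate
Product: 6 methyl 4-hexadecyl-2-oxo-2H-pyran-6-carboxylate, via oxalyl enoate 5 (not isolated)
Conditions: KOMe, THF, 0 °C → rt; then HCl/dioxane, 60 °C
Reagents that add atoms: none
Why: Vinylogous Claisen condensation under equilibrating alkoxide conditions should acylate the γ-methyl group (the product is a fully conjugated enolate), and acid then closes the enol oxygen onto the cis ester to give the 2-pyrone.

Step 3
Reactants: 6 methyl 4-hexadecyl-2-oxo-2H-pyran-6-carboxylate; 7 (5S)-5-[(1S,2R,5S)-menthyloxy]furan-2(5H)-one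
Product: 8 endo bridged-lactone cycloadduct
Conditions: CH2Cl2, 13 kbar, 40 °C
Reagents that add atoms: none
Why: Diels–Alder reaction of the 2-pyrone under high pressure (which also suppresses loss of CO2); the C4 ester ("ortho") and the C2 alkyl group ("para") should direct the lactone-carbonyl carbon of 7 to C4, the endo transition state places the γ-lactone anti to the bridging lactone, and addition anti to the menthyloxy group fixes C1, C4a and C8a.

Step 4
Reactants: 8 endo bridged-lactone cycloadduct
Product: 9 ring-A carboxylic acid with cis-fused menthyloxy γ-lactone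
Conditions: SmI2, THF/HMPA, MeOH, −78 °C; aq. HCl work-up
Reagents that add atoms: none
Why: SmI2 reductive cleavage of the α-acyloxy (and allylic) C4–O bond gives an ester dienolate that should be protonated at C4 from the face the carboxylate left, anti to the adjacent C4a–C5 bond, so the C4 ester ends cis to C4a–C5 while the C1 carboxyl stays on the former bridge face, trans to C8a–C8.

Step 5
Reactants: 9 ring-A carboxylic acid with cis-fused menthyloxy γ-lactone
Product: 10 ring-A dimethyl ester with cis-fused menthyloxy γ-lactone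
Conditions: TMSCHN2, PhMe/MeOH, 0 °C
Reagents that add atoms: (trimethylsilyl)diazomethane, C[Si](C)(C)C=[N+]=[N-]
Why: Esterification of the free acid with a diazoalkane under neutral conditions, so that none of the epimerisable centres is touched.

Step 6
Reactants: 10 ring-A dimethyl ester with cis-fused menthyloxy γ-lactone
Product: 11 ring-A hydroxy lactone (lactol)
Conditions: 2 M HCl, dioxane, 45 °C
Reagents that add atoms: water, O
Why: Acid hydrolysis of the acyl alkyl acetal should release menthol and leave the cyclic hemiacetal of the cis C8a-formyl C4a-carboxylic acid; no ring-A stereocentre is involved and the anomeric mixture is inconsequential.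

Step 7
Reactants: 11 ring-A hydroxy lactone (lactol)
Product: 12 2-ethenyl-4-hexadecyl-3,6-bis(methoxycarbonyl)cyclohex-4-ene-1-carboxylic acid
Conditions: Ph3PCH3Br, KHMDS, THF, −78 → 0 °C; work-up at pH 3
Reagents that add atoms: methyltriphenylphosphonium bromide, C[P+](c1ccccc1)(c1ccccc1)c1ccccc1.[Br-]
Why: Wittig methylenation of the lactol through its open aldehyde–carboxylate form; the carboxylate shields C4a–H, and salt-free ylide at low temperature is meant to outrun enolisation at C8a.

Step 8
Reactants: 12 2-ethenyl-4-hexadecyl-3,6-bis(methoxycarbonyl)cyclohex-4-ene-1-carboxylic acid; 3 methyl (2E)-3-methylnonadec-2-enoate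
Product: 14 methyl 2-(cyclohexenylcarbonyl)-3-methylidenenonadecanoate, via acyl imidazolide 13 (not isolated)
Conditions: 12, CDI, THF, rt; added to 3 (2.2 equiv) + LDA, THF/DMPU, −78 °C; AcOH quench at −78 °C
Reagents that add atoms: none
Why: Claisen-type C-acylation of the lithium dienolate formed by γ-deprotonation of the methyl group syn to the ester of 3; dienolates are acylated at the α-carbon, which should give the β,γ-unsaturated β-keto ester (C6 as an inconsequential epimer/enol mixture), and the second equivalent of dienolate takes up the acidic product proton.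

Step 9
Reactants: 14 methyl 2-(cyclohexenylcarbonyl)-3-methylidenenonadecanoate
Product: 16 trimethyl (1S,4R,4aS,8aR)-2,7-dihexadecyl-5-oxo-1,4,4a,5,8,8a-hexahydronaphthalene-1,4,6-tricarboxylate, via C7=C8 keto ester 15 (not isolated)
Conditions: (H2IMes)(PCy3)Cl2Ru=CHPh (5 mol %), PhMe, 60 °C; then Et3N (cat.), CH2Cl2, rt
Reagents that add atoms: none
Why: Ring-closing olefin metathesis: the Ru alkylidene loads on the monosubstituted C8a vinyl group and closes onto the 1,1-disubstituted C7 alkene through a metallacyclobutane, releasing ethene and forming C7=C8 in a six-membered ring (closure onto a gem-disubstituted olefin to a trisubstituted cyclohexene). The primary product 15 is a β,γ-unsaturated β-keto ester; Et3N removes the doubly activated C6–H, and protonation of the dienolate at C8 moves the alkene to C6=C7, conjugated with both carbonyls, so the metathesis bond stays as the C7–C8 single bond. The closest known reaction type is RCM to cyclohexenes followed by base-mediated β,γ to α,β isomerisation of unsaturated carbonyl compounds. No new stereocentre remains (C6 becomes sp2), and the cis ring fusion is inherited from C4a and C8a set in step 3. The step needs chemoselectivity for the two terminal alkenes over the trisubstituted ring-A alkene, which should be inert to the catalyst, and the isomerisation must not epimerise C4a, C4 or C1; the large acidity gap between C6–H and the other α-protons and the weak amine base should secure this.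

Compound list
1 | octadecan-2-one | CCCCCCCCCCCCCCCCC(C)=O | starting material
2 | trimethyl phosphonoacetate | COC(=O)CP(=O)(OC)OC | starting material
3 | methyl (2E)-3-methylnonadec-2-enoate | CCCCCCCCCCCCCCCC/C(C)=C/C(=O)OC | intermediate
4 | dimethyl oxalate | COC(=O)C(=O)OC | starting material
5 | dimethyl (2Z)-3-hexadecyl-5-oxohex-2-enedioate (oxalyl enoate; formed as its potassium enolate) | CCCCCCCCCCCCCCCC/C(CC(=O)C(=O)OC)=C/C(=O)OC | intermediate
6 | methyl 4-hexadecyl-2-oxo-2H-pyran-6-carboxylate | CCCCCCCCCCCCCCCCC1=CC(=O)OC(C(=O)OC)=C1 | intermediate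
7 | (5S)-5-{[(1S,2R,5S)-5-methyl-2-(propan-2-yl)cyclohexyl]oxy}furan-2(5H)-one | O=C1C=C[C@@H](O[C@H]2C[C@@H](C)CC[C@@H]2C(C)C)O1 | starting material
8 | endo cycloadduct: 2-oxabicyclo[2.2.2]octenone with lactone bridge C1–C(=O)–O–C4, CO2Me on C4, hexadecyl on C2 (C2=C3), and the γ-lactone acetal C4a–C5(=O)–O–C8H(O-menthyl)–C8a cis-fused anti to the bridge, menthyloxy anti to the bicycle (C8 S) | CCCCCCCCCCCCCCCCC1=C[C@]2(C(=O)OC)OC(=O)[C@H]1[C@H]3[C@@H]2C(=O)O[C@@H]3O[C@H]4C[C@@H](C)CC[C@@H]4C(C)C | intermediate
9 | ring-A acid: cyclohex-2-ene with C1 CO2H, C2 hexadecyl, C4 CO2Me and the (8S)-menthyloxy γ-lactone cis-fused at C4a/C8a; C4 ester, C4a–C5 and C8a–C8 mutually cis, C1 carboxyl trans to them (spatial arrangement as in the target) | CCCCCCCCCCCCCCCCC1=C[C@@H](C(=O)OC)[C@H]2C(=O)O[C@H](O[C@H]3C[C@@H](C)CC[C@@H]3C(C)C)[C@H]2[C@@H]1C(=O)O | intermediate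
10 | methyl ester of 9 at C1 (same configuration) | CCCCCCCCCCCCCCCCC1=C[C@@H](C(=O)OC)[C@H]2C(=O)O[C@H](O[C@H]3C[C@@H](C)CC[C@@H]3C(C)C)[C@H]2[C@@H]1C(=O)OC | intermediate
11 | lactol: hydroxy γ-lactone C4a–C5(=O)–O–C8H(OH)–C8a on the ring-A diester (anomeric mixture; ring-A configuration as in 10) | CCCCCCCCCCCCCCCCC1=C[C@@H](C(=O)OC)[C@H]2C(=O)OC(O)[C@H]2[C@@H]1C(=O)OC | intermediate
12 | 2-ethenyl-4-hexadecyl-3,6-bis(methoxycarbonyl)cyclohex-4-ene-1-carboxylic acid; CO2H, vinyl and the C6 ester mutually cis, C3 ester trans (target C4a, C8a, C4, C1 configuration) | CCCCCCCCCCCCCCCCC1=C[C@@H](C(=O)OC)[C@@H](C(=O)O)[C@@H](C=C)[C@@H]1C(=O)OC | intermediate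
13 | acyl imidazolide of 12 | CCCCCCCCCCCCCCCCC1=C[C@@H](C(=O)OC)[C@@H](C(=O)n2ccnc2)[C@@H](C=C)[C@@H]1C(=O)OC | intermediate
14 | methyl 2-{[2-ethenyl-4-hexadecyl-3,6-bis(methoxycarbonyl)cyclohex-4-en-1-yl]carbonyl}-3-methylidenenonadecanoate (ring configuration as in 12; C6 epimers/enol) | CCCCCCCCCCCCCCCCC1=C[C@@H](C(=O)OC)[C@@H](C(=O)C(C(=O)OC)C(=C)CCCCCCCCCCCCCCCC)[C@@H](C=C)[C@@H]1C(=O)OC | intermediate
15 | trimethyl 2,7-dihexadecyl-5-oxo-1,4,4a,5,6,8a-hexahydronaphthalene-1,4,6-tricarboxylate (C7=C8 isomer of the target; C6 epimers) | CCCCCCCCCCCCCCCCC1=C[C@@H](C(=O)OC)[C@H]2C(=O)C(C(=O)OC)C(CCCCCCCCCCCCCCCC)=C[C@H]2[C@@H]1C(=O)OC | intermediate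
16 | trimethyl (1S,4R,4aS,8aR)-2,7-dihexadecyl-5-oxo-1,4,4a,5,8,8a-hexahydronaphthalene-1,4,6-tricarboxylate | CCCCCCCCCCCCCCCCC1=C[C@@H](C(=O)OC)[C@H]2C(=O)C(C(=O)OC)=C(CCCCCCCCCCCCCCCC)C[C@H]2[C@@H]1C(=O)OC | target

Total step count: 9. Longest linear sequence: 9 steps (1 → 16).

Steps most likely to fail

Step 3. Two electron-poor partners may not combine even under pressure, the regiochemistry may be reversed, or the adduct may lose CO2. The fallback sets out from 6 and uses the far more reactive maleic anhydride (PhMe, 110 °C) to give the racemic endo lactone–anhydride adduct F1. SmI2 cleavage as in step 4 should give the racemic anhydride acid F2. LiAlH(OtBu)3 (THF, −78 °C) should reduce the less hindered anhydride carbonyl, the one on C8a remote from the cis C4 ester, to the racemic hydroxy lactone acid F3. Acetalisation with (1S,2R,5S)-menthol (CSA, PhH, azeotropic removal of water) then gives 9 together with the diastereomeric menthyl acetal of the enantiomeric core F4, which is removed by crystallisation or chromatography. The route is rejoined at 9.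

Step 8. The basic dienolate may take a proton from C4a, C4 or C1 (epimerisation, ketene formation from the acyl imidazolide) or be acylated at the γ-carbon. The fallback sets out from 12. The acyl imidazolide 13 is treated with magnesium methyl malonate (THF, rt), a neutral decarboxylative Claisen condensation, to give the ring-A β-keto ester F5. In(OTf)3-catalysed addition of its active methylene to octadec-1-yne (intermolecular Conia-ene-type 2-alkenylation, PhMe, 80 °C) then installs the C7 alkene with its hexadecyl chain and comes back to the route at 14.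

Step 7. The ylide may epimerise C8a next to the aldehyde, or the ester α-centres, before olefination is complete. The fallback sets out from 11. Addition of Me3SiCH2MgCl/CeCl3 (THF, −78 °C), a non-basic organocerium reagent, to the open aldehyde and acidic work-up should give the β-silyl γ-lactone F6. TBAF (THF, 0 °C) then fragments it in the way 2-(trimethylsilyl)ethyl esters are cleaved, with loss of the silyl group and the lactone oxygen, to the vinyl acid; the route is rejoined at 12.

Further compounds
F1 | step 3 | racemic endo maleic anhydride cycloadduct of 6 (one enantiomer drawn) | CCCCCCCCCCCCCCCCC1=C[C@]2(C(=O)OC)OC(=O)[C@H]1[C@H]3[C@@H]2C(=O)OC3=O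
F2 | step 3 | racemic ring-A acid with cis-fused anhydride at C4a/C8a (one enantiomer drawn) | CCCCCCCCCCCCCCCCC1=C[C@@H](C(=O)OC)[C@H]2C(=O)OC(=O)[C@H]2[C@@H]1C(=O)O
F3 | step 3 | racemic ring-A acid with hydroxy γ-lactone (lactol carbon on C8a; one enantiomer drawn) | CCCCCCCCCCCCCCCCC1=C[C@@H](C(=O)OC)[C@H]2C(=O)OC(O)[C@H]2[C@@H]1C(=O)O
F4 | step 3 | diastereomer of 9: (1S,2R,5S)-menthyl acetal of the enantiomeric ring-A core | CCCCCCCCCCCCCCCCC1=C[C@H](C(=O)OC)[C@@H]2C(=O)O[C@@H](O[C@H]3C[C@@H](C)CC[C@@H]3C(C)C)[C@@H]2[C@H]1C(=O)O
F5 | step 8 | methyl 3-[2-ethenyl-4-hexadecyl-3,6-bis(methoxycarbonyl)cyclohex-4-en-1-yl]-3-oxopropanoate | CCCCCCCCCCCCCCCCC1=C[C@@H](C(=O)OC)[C@@H](C(=O)CC(=O)OC)[C@@H](C=C)[C@@H]1C(=O)OC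
F6 | step 7 | γ-lactone C4a–C5(=O)–O–C8H(CH2SiMe3)–C8a on the ring-A diester (C8 epimers) | CCCCCCCCCCCCCCCCC1=C[C@@H](C(=O)OC)[C@H]2C(=O)OC(C[Si](C)(C)C)[C@H]2[C@@H]1C(=O)OC
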